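The target is cut at C3–C11' and C1–C13', the two bonds that tie the guaianolide half (C1–C15) to the seco-eudesmanolide half (primed) in the bicyclo[2.2.1]heptene ring. The key step exploits the 1,4-dicarbonyl relation C2(=O)–C3–C11'–C12'(=O) of the 7-oxonorbornene with its spiro lactone: the C3 ketone enolate and the C11' lactone enolate, already tethered through C1–C13', are oxidised together so that C3–C11' forms, ring C1–C2–C3–C11'–C13' closes and both stereocentres are set in one operation. Its precursor is the C1-quaternary keto lactone from Michael addition of a hydroazulenone dienolate to the lower α-methylene lactone; both halves come from (R)-carvone through one transposed allylic alcohol.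

Key step: step 26

Remark on numbering and stereochemistry: ring atoms of carvone-derived intermediates carry the labels of the target atoms they become (carvone C6, C1, C2, C3, C4, C5 = C8, C9, C10, C1, C6, C7 in the upper series and C8', C9', C10', C5', C6', C7' in the lower series); β is the face of the C7/C7' side chain. The stereodescriptors of the key-step precursor and product were checked against the target and found consistent; with the C6-hydroxylation/transposition mapping used here both C7 and C7' correspond to C5 of (R)-carvone, not of its enantiomer.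

Assumption: ethyl N,N-diisopropylcarbamate and (−)-sparteine are taken as purchasable reagents; the oxirane carbon of the masked isopropenyl group (compounds 3–8 and 29–36) is carried as both epimers because it becomes sp2.

Step 1
Reactants: 1 (R)-carvone
Product: 4 trans-6-hydroxy-8,9-epoxycarvone, via silyl dienol ether 2 (not isolated), via silyloxy epoxy ketone 3 (not isolated)
Conditions: LiN(iPr)2, Me3SiCl, THF, −78 °C; mCPBA (2.2 equiv), NaHCO3, CH2Cl2, −20 → 0 °C; K2CO3 (cat.), MeOH, 0 °C
Reagents that add atoms: mCPBA (3-chloroperoxybenzoic acid), OOC(=O)c1cccc(Cl)c1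
Why: Kinetic deprotonation at C8 and O-silylation give the cross-conjugated dienol ether, which the peracid should oxidise anti to the C7 side chain (Rubottom oxidation, trans hydroxy ketone), while the second equivalent epoxidises the isopropenyl group (Prilezhaev epoxidation) in preference to the electron-poor enone, masking it as the later C11–C13 unit.

Step 2
Reactants: 4 trans-6-hydroxy-8,9-epoxycarvone
Product: 5 silyl ether of 4
Conditions: t-BuMe2SiCl, imidazole, DMF, rt
Reagents that add atoms: tert-butyldimethylsilyl chloride, CC(C)(C)[Si](C)(C)Cl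
Why: Routine O-silylation of the secondary α-hydroxy ketone under conditions that leave the oxirane untouched.

Step 3
Reactants: 5 silyl ether of 4
Product: 6 bis-epoxy ketone
Conditions: H2O2 (30 % aq.), NaOH (cat.), MeOH, 0 °C
Reagents that add atoms: hydrogen peroxide, OO
Why: Weitz–Scheffer epoxidation, in which hydroperoxide adds axially to the enone β-carbon anti to the C7 side chain, so the ring epoxide should form on the α face.

Step 4
Reactants: 6 bis-epoxy ketone
Product: 7 transposed allylic alcohol
Conditions: N2H4·H2O, AcOH (cat.), MeOH, 0 °C → rt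
Reagents that add atoms: none
Why: Wharton transposition, in which the epoxy hydrazone fragments with loss of N2 to the allylic alcohol, deleting the C9 oxygen, creating C9=C10 and keeping the α C–O bond at C1 (C5' in the lower series).

Step 5
Reactants: 7 transposed allylic alcohol
Product: 8 saturated cyclohexanol
Conditions: H2 (1 atm), [Ir(cod)(PCy3)(py)]PF6 (5 mol%), CH2Cl2, rt
Reagents that add atoms: none
Why: Hydroxyl-directed homogeneous hydrogenation, in which the cationic iridium catalyst bound to the α-OH at C1 delivers H2 to the α face of C9=C10, so the C10 methyl should end β (cis to the C7 side chain); the masked isopropenyl group cannot compete.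

Step 6
Reactants: 8 saturated cyclohexanol
Product: 9 allylic diol
Conditions: Et2AlCl, Li(NC9H18) [lithium 2,2,6,6-tetramethylpiperidide], toluene, 0 °C (diethylaluminium amide formed in the flask, 4 equiv)
Reagents that add atoms: none
Why: Aluminium-amide-promoted isomerisation of the 2,2-disubstituted oxirane to the allylic alcohol by syn β-elimination at the unhindered methyl group unveils C11(=C13)–C12H2OH.

Step 7
Reactants: 9 allylic diol
Product: 10 primary silyl ether
Conditions: t-BuMe2SiCl (1.05 equiv), imidazole, CH2Cl2, 0 °C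
Reagents that add atoms: tert-butyldimethylsilyl chloride, CC(C)(C)[Si](C)(C)Cl
Why: The unhindered primary allylic hydroxyl should be silylated selectively over the secondary C1 hydroxyl flanked by the axial C10 methyl.

Step 8
Reactants: 10 primary silyl ether
Product: 11 cyclohexanone
Conditions: DMP (triacetoxy periodinane), NaHCO3, CH2Cl2, rt
Reagents that add atoms: none
Why: Buffered periodinane oxidation of the secondary alcohol is non-enolising and should keep the kinetically set axial C10 methyl in place.

Step 9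
Reactants: 11 cyclohexanone
Product: 13 cycloheptanone, via silyl ketone 12 (not isolated)
Conditions: Me3SiCHN2, BF3·OEt2, CH2Cl2, −78 °C; aq. NaHCO3, then SiO2
Reagents that add atoms: trimethylsilyldiazomethane, C[Si](C)(C)C=[N+]=[N-]
Why: Lewis-acid-promoted diazoalkane homologation (Tiffeneau–Demjanov type) in which the less substituted α-carbon C6 migrates, inserting C5 between C1 and C6; the α-silyl ketone is protodesilylated on work-up and the low temperature protects C10.

Step 10
Reactants: 13 cycloheptanone
Product: 15 enol triflate, via potassium enolate 14 (not isolated)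
Conditions: KN(SiMe3)2, THF, −78 °C; PhNTf2, −78 °C
Reagents that add atoms: N-phenylbis(trifluoromethanesulfonimide), O=S(=O)(N(c1ccccc1)S(=O)(=O)C(F)(F)F)C(F)(F)F
Why: Kinetic deprotonation occurs at the CH2 carbon C5 and not at the methine C10, so O-triflation fixes the C1=C5 enol triflate without touching the C10 stereocentre.

Step 11
Reactants: 15 enol triflate; 16 but-3-yn-2-ol (racemic)
Product: 18 enynyl acetate, via enynol 17 (not isolated)
Conditions: Pd(PPh3)4 (5 mol%), CuI (10 mol%), Et3N, THF, rt; Ac2O, DMAP, rt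
Reagents that add atoms: acetic anhydride, CC(=O)OC(C)=O
Why: Sonogashira coupling of the alkenyl triflate (zerovalent palladium, copper acetylide) followed by acetylation in the same flask; the racemic carbinol is acceptable because that carbon (C4) is planarised in the next step.

Step 12
Reactants: 18 enynyl acetate
Product: 21 cis-fused hydroazulenone, via acetoxy vinylallene 19 (not isolated), via cyclopentadienyl acetate 20 (not isolated)
Conditions: Ph3PAuCl (5 mol%), AgSbF6 (5 mol%), wet CH2Cl2, rt
Reagents that add atoms: none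
Why: Monovalent gold triggers a 1,3-acyloxy shift to the acetoxy vinylallene, Nazarov-type 4π closure forms C4–C5, a 1,2-hydride shift and hydrolysis of the dienyl acetate give the cyclopentenone with the ketone at C2; the ring-fusion configuration is irrelevant because C1 and C5 become sp2 in the dienolate of step 25.

Step 13
Reactants: 22 allyl alcohol
Product: 23 allyl silyl ether
Conditions: t-BuPh2SiCl, imidazole, CH2Cl2, rt
Reagents that add atoms: tert-butyldiphenylsilyl chloride, CC(C)(C)[Si](Cl)(c1ccccc1)c1ccccc1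
Why: Routine silylation; the diphenylsilyl group is chosen so that it outlasts the later selective cleavage of a secondary tert-butyldimethylsilyl ether.

Step 14
Reactants: 23 allyl silyl ether
Product: 24 primary boronic ester
Conditions: pinacolborane, [Ir(cod)Cl]2 (1.5 mol%), dppb (3 mol%), CH2Cl2, rt
Reagents that add atoms: pinacolborane, CC1(C)OBOC1(C)C
Why: Iridium-catalysed hydroboration of a terminal alkene places boron on the terminal carbon (anti-Markovnikov).

Step 15
Reactants: 24 primary boronic ester; 25 ethyl N,N-diisopropylcarbamate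
Product: 28 (R)-secondary boronic ester, via lithiated carbamate 26 (not isolated), via boronate complex 27 (not isolated)
Conditions: 25, s-BuLi, (−)-sparteine, Et2O, −78 °C; 24, −78 °C; MgBr2·OEt2, then reflux
Reagents that add atoms: none
Why: Sparteine-mediated lithiation–borylation, in which the (S)-lithiated carbamate is borylated with retention and the 1,2-metallate shift displaces the carbamate with inversion, which should give the (R)-boronic ester that carries C4' and its methyl.

Step 16
Reactants: 7 transposed allylic alcohol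
Product: 29 transposed enone
Conditions: MnO2 (excess), CH2Cl2, rt
Reagents that add atoms: none
Why: Chemoselective oxidation of the allylic secondary alcohol gives the enone whose carbonyl carbon is C5' and whose alkene is C10'=C9'.

Step 17
Reactants: 29 transposed enone
Product: 31 tertiary α-hydroxy ketone, via hydroperoxide 30 (not isolated)
Conditions: Mn(dpm)3 (10 mol%), PhSiH3, O2 (1 atm), i-PrOH/CH2Cl2, 0 °C; P(OEt)3
Reagents that add atoms: dioxygen, O=O
Why: Mukaiyama-type hydration (hydrogen-atom transfer from a manganese hydride to C9', O2 capture of the tertiary α-keto radical, phosphite reduction); axial capture on the chair that keeps the C7'/C8' substituents equatorial should place the hydroxyl β, cis to the C7' side chain.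

Step 18
Reactants: 31 tertiary α-hydroxy ketone
Product: 32 trisylhydrazone
Conditions: 2,4,6-(i-Pr)3C6H2SO2NHNH2, THF, 4 Å MS, rt
Reagents that add atoms: 2,4,6-triisopropylbenzenesulfonohydrazide, CC(C)c1cc(C(C)C)c(S(=O)(=O)NN)c(C(C)C)c1
Why: Condensation of the ketone with the arenesulfonyl hydrazide without added acid spares the oxirane and the silyl ether.

Step 19
Reactants: 32 trisylhydrazone; 28 (R)-secondary boronic ester
Product: 36 side-chain cyclohexene, via alkenyllithium 33 (not isolated), via boronate complex 34 (not isolated), via iodo boronic ester 35 (not isolated)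
Conditions: s-BuLi (3.05 equiv), THF, −78 → 0 °C; 28, −78 °C → rt; I2, THF, −78 °C; NaOMe, MeOH, −78 → 0 °C
Reagents that add atoms: none
Why: The Shapiro reaction gives the C5' alkenyllithium regiospecifically (only C6' carries α-hydrogens), and Zweifel olefination (boronate formation, iodine-induced 1,2-migration of the secondary alkyl group with retention, methoxide-induced anti-elimination) joins C5' to C4' with the C4' configuration unchanged.

Step 20
Reactants: 36 side-chain cyclohexene
Product: 37 allylic alcohol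
Conditions: Et2AlCl, Li(NC9H18), toluene, 0 °C (5 equiv)
Reagents that add atoms: none
Why: The same aluminium-amide epoxide-to-allylic-alcohol isomerisation as in step 6 unveils C11'(=C13')–C12'H2OH; the tertiary hydroxyl only consumes one equivalent of base.

Step 21
Reactants: 37 allylic alcohol
Product: 39 acrylic acid, via enal 38 (not isolated)
Conditions: MnO2, CH2Cl2, rt, filter; NaClO2, NaH2PO4, 2-methyl-2-butene, t-BuOH/H2O, 0 °C
Reagents that add atoms: sodium chlorite, [Na+].[O-]Cl=O
Why: MnO2 oxidises only the primary allylic alcohol and Pinnick oxidation takes the enal to the acid, with the scavenger alkene protecting the ring alkene from hypochlorite.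

Step 22
Reactants: 39 acrylic acid
Product: 40 hydroxy acid
Conditions: HF·pyridine, pyridine, THF, 0 °C → rt
Reagents that add atoms: none
Why: Buffered fluoride should cleave the secondary tert-butyldimethylsilyl ether at C8' while the primary tert-butyldiphenylsilyl ether survives; the product is used at once to avoid acid-catalysed closure to the trans lactone.

Step 23
Reactants: 40 hydroxy acid
Product: 41 cis-fused methylene lactone
Conditions: PPh3, DIAD, THF (dilute), 0 °C → rt
Reagents that add atoms: none
Why: Mitsunobu lactonisation, in which the carboxylate displaces the activated C8' oxygen intramolecularly with inversion, turning the trans hydroxy acid into the cis-fused α-methylene γ-lactone; the tertiary alcohol cannot be activated.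

Step 24
Reactants: 41 cis-fused methylene lactone
Product: 42 lower lactone
Conditions: Et3SiOTf, 2,6-lutidine, CH2Cl2, −78 → 0 °C
Reagents that add atoms: triethylsilyl triflate, CC[Si](CC)(CC)OS(=O)(=O)C(F)(F)F
Why: Silyl triflate with a non-nucleophilic base protects the hindered tertiary allylic alcohol without touching the Michael acceptor.

Step 25
Reactants: 21 cis-fused hydroazulenone; 42 lower lactone
Product: 44 keto lactone precursor, via potassium dienolate 43 (not isolated)
Conditions: KN(SiMe3)2 (0.95 equiv), THF, 0 °C, 30 min; −78 °C, 42; AcOH, −78 °C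
Reagents that add atoms: none
Why: Michael addition in which a slight deficit of base lets the enolates equilibrate to the fully substituted linear dienolate O–C2=C1–C5=C4, which should attack the exocyclic methylene C13' through its α-carbon C1; the cycloheptene chair with equatorial C7/C8 substituents holds the C10 methyl axial on the β face so the acceptor comes from the α face, and the cold acid quench prevents retro-Michael and gives the β,γ-enone directly.

Step 26
Reactants: 44 keto lactone precursor
Product: 46 spiro-lactone norbornenone, via dilithium bis-enolate 45 (not isolated)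
Conditions: LiN(iPr)2 (2.3 equiv), THF, −78 °C; Fe(acac)3 (2.2 equiv), THF, −78 °C → rt, 0.01 M
Reagents that add atoms: none
Why: Double deprotonation gives the C2 dienolate (only C3 carries α-hydrogens once C1 is quaternary, and this more acidic site is deprotonated first, which blocks retro-Michael loss of C1) and the C11' lactone enolate; trivalent iron oxidises the dienolate to a C3-centred allylic α-keto radical that adds to C11' of the lactone enolate, and a second electron transfer from the resulting radical anion completes the C3–C11' bond. The closest known reaction type is the intramolecular oxidative heterocoupling of a ketone enolate with an ester or amide enolate by Fe(acac)3 or divalent copper carboxylates. Ring C1–C2–C3–C11'–C13' closes 5-exo-trig with respect to the C11'=C12' enolate bond; bonding through the γ-carbon C5 would need a four-membered ring. C3 is fixed by the C1–C13' tether (only the cis-bicycle can form), and C11' is set by approach of C3 on the convex face of the cis-fused lactone enolate, anti to C6' at C7', which puts the lactone carbonyl endo over C4=C5. The step needs heterocoupling over intermolecular homocoupling and facial selectivity at C11'; the tether with high dilution secures the first, the lactone ring fusion the second, and every other acidic site is silylated.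

Step 27
Reactants: 46 spiro-lactone norbornenone
Product: 47 anti alcohol
Conditions: NaBH4, MeOH/CH2Cl2, −40 → 0 °C
Reagents that add atoms: none
Why: Hydride reduction of the bridging ketone from the C4=C5 alkene face, because the other face is screened by the exo C7' substituent on the spiro carbon, should give the C2 alcohol anti to the alkene; the lactone is not reduced.

Step 28
Reactants: 47 anti alcohol
Product: 48 pentaol
Conditions: Bu4NF, AcOH (1:1), THF, rt → 40 °C
Reagents that add atoms: none
Why: Buffered fluoride cleaves all four silyl ethers (C8, C12, C10', C1') without opening the lactone.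

Step 29
Reactants: 48 pentaol
Product: 51 bis-lactone diol, via enal 49 (not isolated), via lactol 50 (not isolated)
Conditions: MnO2 (excess), CH2Cl2, rt
Reagents that add atoms: none
Why: MnO2 oxidises only the allylic primary alcohol C12; the enal closes with the trans C8 hydroxyl to the allylic lactol, which is oxidised further to the upper α-methylene γ-lactone, while saturated and tertiary alcohols do not react.

Step 30
Reactants: 51 bis-lactone diol
Product: 52 CNP0257312.1
Conditions: Ac2O, pyridine, DMAP (cat.), CH2Cl2, 0 °C → rt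
Reagents that add atoms: acetic anhydride, CC(=O)OC(C)=O
Why: Acetylation of the secondary C2 and primary C1' hydroxyls; the tertiary allylic C10' hydroxyl should be too hindered to react under these conditions.

Compound list

1 | (R)-carvone, (5R)-2-methyl-5-(prop-1-en-2-yl)cyclohex-2-en-1-one | CC1=CC[C@H](CC1=O)C(C)=C | starting material
2 | trimethylsilyl dienol ether of 1 (C9(OSiMe3)=C8, C10=C1) | C[Si](C)(C)OC1=C[C@@H](CC=C1C)C(C)=C | intermediate
3 | trans-6-(trimethylsilyloxy)-8,9-epoxycarvone (C8–O α; oxirane epimers) | C[Si](C)(C)O[C@@H]1C(=O)C(C)=CC[C@H]1C2(C)CO2 | intermediate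
4 | trans-6-hydroxy-8,9-epoxycarvone (C8–OH α, anti to the C7 side chain; oxirane epimers) | O[C@@H]1C(=O)C(C)=CC[C@H]1C2(C)CO2 | intermediate
5 | tert-butyldimethylsilyl ether of 4 | CC(C)(C)[Si](C)(C)O[C@@H]1C(=O)C(C)=CC[C@H]1C2(C)CO2 | intermediate
6 | bis-epoxy ketone (C10–C1 ring epoxide α, C9 ketone, C8–OTBS α, C7 methyloxiranyl β) | CC(C)(C)[Si](C)(C)O[C@@H]1C(=O)[C@]2(C)O[C@@H]2C[C@H]1C3(C)CO3 | intermediate
7 | allylic alcohol (C1–OH α, C9=C10, C8–OTBS α, C7 methyloxiranyl β); in lower-series labels C5'–OH, C9'=C10' | CC(C)(C)[Si](C)(C)O[C@@H]1C=C(C)[C@H](O)C[C@H]1C2(C)CO2 | intermediate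
8 | cyclohexanol (C1–OH α, C10–Me β, C8–OTBS α, C7 methyloxiranyl β) | CC(C)(C)[Si](C)(C)O[C@@H]1C[C@@H](C)[C@H](O)C[C@H]1C2(C)CO2 | intermediate
9 | allylic diol (C7 side chain C(=CH2)CH2OH) | CC(C)(C)[Si](C)(C)O[C@@H]1C[C@@H](C)[C@H](O)C[C@H]1C(=C)CO | intermediate
10 | bis-silyl ether with free C1–OH | CC(C)(C)[Si](C)(C)O[C@@H]1C[C@@H](C)[C@H](O)C[C@H]1C(=C)CO[Si](C)(C)C(C)(C)C | intermediate
11 | cyclohexanone (C1 ketone, C10–Me β axial) | CC(C)(C)[Si](C)(C)O[C@@H]1C[C@@H](C)C(=O)C[C@H]1C(=C)CO[Si](C)(C)C(C)(C)C | intermediate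
12 | α-trimethylsilyl cycloheptanone (silyl group on C5) | CC(C)(C)[Si](C)(C)O[C@@H]1C[C@@H](C)C(=O)C([Si](C)(C)C)C[C@H]1C(=C)CO[Si](C)(C)C(C)(C)C | intermediate
13 | cycloheptanone (C1 ketone, C10–Me β, C8–OTBS α, C7 β side chain C(=CH2)CH2OTBS) | CC(C)(C)[Si](C)(C)O[C@@H]1C[C@@H](C)C(=O)CC[C@H]1C(=C)CO[Si](C)(C)C(C)(C)C | intermediate
14 | potassium enolate of 13 (C1=C5) | CC(C)(C)[Si](C)(C)O[C@@H]1C[C@@H](C)C(O[K])=CC[C@H]1C(=C)CO[Si](C)(C)C(C)(C)C | intermediate
15 | cycloheptenyl triflate (C1(OTf)=C5) | CC(C)(C)[Si](C)(C)O[C@@H]1C[C@@H](C)C(OS(=O)(=O)C(F)(F)F)=CC[C@H]1C(=C)CO[Si](C)(C)C(C)(C)C | intermediate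
16 | but-3-yn-2-ol (racemic) | CC(O)C#C | starting material
17 | enynol (C1–C2≡C3–C4H(OH)CH3, carbinol epimers) | CC(C)(C)[Si](C)(C)O[C@@H]1C[C@@H](C)C(C#CC(C)O)=CC[C@H]1C(=C)CO[Si](C)(C)C(C)(C)C | intermediate
18 | enynyl acetate | CC(C)(C)[Si](C)(C)O[C@@H]1C[C@@H](C)C(C#CC(C)OC(C)=O)=CC[C@H]1C(=C)CO[Si](C)(C)C(C)(C)C | intermediate
19 | acetoxy vinylallene (C5=C1–C2(OAc)=C3=C4) | CC(C)(C)[Si](C)(C)O[C@@H]1C[C@@H](C)C(C(OC(C)=O)=C=CC)=CC[C@H]1C(=C)CO[Si](C)(C)C(C)(C)C | intermediate
20 | cyclopentadienyl acetate (C1=C2(OAc), C3=C4) | CC(C)(C)[Si](C)(C)O[C@@H]1C[C@@H](C)C2=C(OC(C)=O)C=C(C)C2C[C@H]1C(=C)CO[Si](C)(C)C(C)(C)C | intermediate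
21 | cis-fused hydroazulenone (C2 ketone, C3=C4, H1 and H5 cis; drawn for one cis ring-fusion isomer, the other serves equally) | CC(C)(C)[Si](C)(C)O[C@@H]1C[C@@H](C)[C@H]2C(=O)C=C(C)[C@H]2C[C@H]1C(=C)CO[Si](C)(C)C(C)(C)C | intermediate
22 | allyl alcohol | C=CCO | starting material
23 | allyl tert-butyldiphenylsilyl ether | C=CCO[Si](c1ccccc1)(c1ccccc1)C(C)(C)C | intermediate
24 | 2-[3-(tert-butyldiphenylsilyloxy)propyl]-4,4,5,5-tetramethyl-1,3,2-dioxaborolane | CC1(C)OB(CCCO[Si](c2ccccc2)(c2ccccc2)C(C)(C)C)OC1(C)C | intermediate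
25 | ethyl N,N-diisopropylcarbamate | CCOC(=O)N(C(C)C)C(C)C | starting material
26 | (S)-1-lithioethyl N,N-diisopropylcarbamate (sparteine complex) | C[C@H]([Li])OC(=O)N(C(C)C)C(C)C | intermediate
27 | lithium boronate complex of 26 and 24 | [Li+].C[C@@H](OC(=O)N(C(C)C)C(C)C)[B-]1(CCCO[Si](c2ccccc2)(c2ccccc2)C(C)(C)C)OC(C)(C)C(C)(C)O1 | intermediate
28 | 2-[(2R)-5-(tert-butyldiphenylsilyloxy)pentan-2-yl]-4,4,5,5-tetramethyl-1,3,2-dioxaborolane | CC1(C)OB(OC1(C)C)[C@H](C)CCCO[Si](c2ccccc2)(c2ccccc2)C(C)(C)C | intermediate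
29 | enone (C5' ketone, C10'=C9', C8'–OTBS trans to the C7' methyloxiranyl group) | CC(C)(C)[Si](C)(C)O[C@@H]1C=C(C)C(=O)C[C@H]1C2(C)CO2 | intermediate
30 | tertiary α-hydroperoxy ketone (C10'–OOH β) | CC(C)(C)[Si](C)(C)O[C@@H]1C[C@@](C)(OO)C(=O)C[C@H]1C2(C)CO2 | intermediate
31 | tertiary α-hydroxy ketone (C10'–OH β, cis to the C7' side chain, trans to C8'–OTBS) | CC(C)(C)[Si](C)(C)O[C@@H]1C[C@@](C)(O)C(=O)C[C@H]1C2(C)CO2 | intermediate
32 | 2,4,6-triisopropylbenzenesulfonyl hydrazone of 31 | CC(C)(C)[Si](C)(C)O[C@@H]1C[C@@](C)(O)C(=NNS(=O)(=O)c2c(C(C)C)cc(C(C)C)cc2C(C)C)C[C@H]1C3(C)CO3 | intermediate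
33 | C5' alkenyllithium (lithium alkoxide at C10') | CC(C)(C)[Si](C)(C)O[C@@H]1C[C@@](C)(O[Li])C([Li])=C[C@H]1C2(C)CO2 | intermediate
34 | lithium alkenyl boronate complex of 33 and 28 | [Li+].CC(C)(C)[Si](C)(C)O[C@@H]1C[C@@](C)(O[Li])C([B-]3(OC(C)(C)C(C)(C)O3)[C@H](C)CCCO[Si](c4ccccc4)(c4ccccc4)C(C)(C)C)=C[C@H]1C2(C)CO2 | intermediate
35 | β-iodo boronic ester (boron on C5', iodine on C6', anti) | CC(C)(C)[Si](C)(C)O[C@@H]1C[C@@](C)(O[Li])C(B3OC(C)(C)C(C)(C)O3)([C@H](C)CCCO[Si](c4ccccc4)(c4ccccc4)C(C)(C)C)C(I)[C@H]1C2(C)CO2 | intermediate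
36 | cyclohexene with (4'R) side chain on C5' (C5'=C6', C10'–OH β, C8'–OTBS α, C7' methyloxiranyl β) | CC(C)(C)[Si](C)(C)O[C@@H]1C[C@@](C)(O)C([C@H](C)CCCO[Si](c2ccccc2)(c2ccccc2)C(C)(C)C)=C[C@H]1C3(C)CO3 | intermediate
37 | allylic alcohol (C7' side chain C(=CH2)CH2OH) | CC(C)(C)[Si](C)(C)O[C@@H]1C[C@@](C)(O)C([C@H](C)CCCO[Si](c2ccccc2)(c2ccccc2)C(C)(C)C)=C[C@H]1C(=C)CO | intermediate
38 | enal (C12' aldehyde) | CC(C)(C)[Si](C)(C)O[C@@H]1C[C@@](C)(O)C([C@H](C)CCCO[Si](c2ccccc2)(c2ccccc2)C(C)(C)C)=C[C@H]1C(=C)C=O | intermediate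
39 | acrylic acid (C12' acid) | CC(C)(C)[Si](C)(C)O[C@@H]1C[C@@](C)(O)C([C@H](C)CCCO[Si](c2ccccc2)(c2ccccc2)C(C)(C)C)=C[C@H]1C(=C)C(=O)O | intermediate
40 | trans hydroxy acid (free C8'–OH α and C10'–OH β) | O[C@@H]1C[C@@](C)(O)C([C@H](C)CCCO[Si](c2ccccc2)(c2ccccc2)C(C)(C)C)=C[C@H]1C(=C)C(=O)O | intermediate
41 | cis-fused α-methylene γ-lactone, (4'R,7'S,8'S,10'R), free C10'–OH | C=C1C(=O)O[C@H]2C[C@@](C)(O)C([C@H](C)CCCO[Si](c3ccccc3)(c3ccccc3)C(C)(C)C)=C[C@H]21 | intermediate
42 | lower lactone (C10'–OSiEt3, C1'–OSiPh2t-Bu) | C=C1C(=O)O[C@H]2C[C@@](C)(O[Si](CC)(CC)CC)C([C@H](C)CCCO[Si](c3ccccc3)(c3ccccc3)C(C)(C)C)=C[C@H]21 | intermediate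
43 | potassium dienolate of 21 (C2(OK)=C1, C4=C5) | CC(C)(C)[Si](C)(C)O[C@@H]1C[C@@H](C)C2=C(O[K])CC(C)=C2C[C@H]1C(=C)CO[Si](C)(C)C(C)(C)C | intermediate
44 | keto lactone precursor (C1 quaternary with C13' α, C2 ketone, C3H2, C4=C5; C11'–H) | CC(C)(C)[Si](C)(C)O[C@@H]2C[C@@H](C)[C@@]3(C[C@H]5C(=O)O[C@H]6C[C@@](C)(O[Si](CC)(CC)CC)C([C@H](C)CCCO[Si](c7ccccc7)(c7ccccc7)C(C)(C)C)=C[C@H]65)C(=O)CC(C)=C3C[C@H]2C(=C)CO[Si](C)(C)C(C)(C)C | intermediate
45 | dilithium bis-enolate of 44 (C2(OLi)=C3–C4=C5 and C11'=C12'(OLi)) | CC(C)(C)[Si](C)(C)O[C@@H]2C[C@@H](C)[C@@]3(CC5=C(O[Li])O[C@H]6C[C@@](C)(O[Si](CC)(CC)CC)C([C@H](C)CCCO[Si](c7ccccc7)(c7ccccc7)C(C)(C)C)=C[C@H]65)C(O[Li])=CC(C)=C3C[C@H]2C(=C)CO[Si](C)(C)C(C)(C)C | intermediate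
46 | spiro-lactone 7-norbornenone (C3–C11' bond; lactone carbonyl endo, C2 ketone) | CC(C)(C)[Si](C)(C)O[C@@H]2C[C@@H](C)[C@]34C[C@]5(C(=O)O[C@H]6C[C@@](C)(O[Si](CC)(CC)CC)C([C@H](C)CCCO[Si](c7ccccc7)(c7ccccc7)C(C)(C)C)=C[C@H]65)[C@H](C(C)=C3C[C@H]2C(=C)CO[Si](C)(C)C(C)(C)C)C4=O | intermediate
47 | C2 alcohol, hydroxyl anti to C4=C5 | CC(C)(C)[Si](C)(C)O[C@@H]2C[C@@H](C)[C@]34C[C@]5(C(=O)O[C@H]6C[C@@](C)(O[Si](CC)(CC)CC)C([C@H](C)CCCO[Si](c7ccccc7)(c7ccccc7)C(C)(C)C)=C[C@H]65)[C@H](C(C)=C3C[C@H]2C(=C)CO[Si](C)(C)C(C)(C)C)[C@H]4O | intermediate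
48 | pentaol (C2, C8, C12, C10', C1' hydroxyls) | O[C@@H]2C[C@@H](C)[C@]34C[C@]5(C(=O)O[C@H]6C[C@@](C)(O)C([C@H](C)CCCO)=C[C@H]65)[C@H](C(C)=C3C[C@H]2C(=C)CO)[C@H]4O | intermediate
49 | C12 enal | O[C@@H]2C[C@@H](C)[C@]34C[C@]5(C(=O)O[C@H]6C[C@@](C)(O)C([C@H](C)CCCO)=C[C@H]65)[C@H](C(C)=C3C[C@H]2C(=C)C=O)[C@H]4O | intermediate
50 | C12 lactol (both anomers) | C=C1C(O)O[C@@H]2C[C@@H](C)[C@]34C[C@]5(C(=O)O[C@H]6C[C@@](C)(O)C([C@H](C)CCCO)=C[C@H]65)[C@H](C(C)=C3C[C@@H]12)[C@H]4O | intermediate
51 | bis-lactone diol (free C2 and C1' hydroxyls) | C=C1C(=O)O[C@@H]2C[C@@H](C)[C@]34C[C@]5(C(=O)O[C@H]6C[C@@](C)(O)C([C@H](C)CCCO)=C[C@H]65)[C@H](C(C)=C3C[C@@H]12)[C@H]4O | intermediate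
52 | CNP0257312.1 | C=C1C(=O)O[C@@H]2C[C@@H](C)[C@]34C[C@]5(C(=O)O[C@H]6C[C@@](C)(O)C([C@H](C)CCCOC(C)=O)=C[C@H]65)[C@H](C(C)=C3C[C@@H]12)[C@H]4OC(C)=O | target

Total step count: 30. Longest linear sequence: 19 steps (steps 1–4, 16–24, 25–30); the upper branch (steps 5–12) and the side-chain branch (steps 13–15) join it at steps 25 and 19.

Steps most likely to fail

Step 26 (key step). The radical intermediates may couple between molecules or be reduced back, the lactone enolate may fragment by retro-Michael cleavage of C1–C13', or C3 may bond on the concave lactone face. The fallback is a two-electron closure of the same bond. It sets out from 44: selective enolisation of the ketone (KN(SiMe3)2, 1.05 equiv, −78 °C) and bromination with N-bromosuccinimide should give the C3 α-bromo ketone F1. LiN(SiMe3)2 (THF, −78 → 0 °C) then forms the lactone enolate, which displaces bromide in an intramolecular 5-exo-tet enolate alkylation. The C3 epimers interconvert through the enol, and a γ-bromo isomer would reach the same bond in an SN2' sense. The fallback returns to the route at 46.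

Step 25. Attack may occur through the γ-carbon C4 or the kinetic C3 enolate and not through C1, facial selectivity at the new quaternary centre may be poor, and the dienolate may act as a base on C7'–H of the lactone (drift to the endocyclic butenolide) or the adduct may revert on warming. The fallback removes the free base. It sets out from 21: thermodynamic silylation (Me3SiCl, NaI, Et3N, MeCN, rt; the silyloxycyclopentadienes equilibrate by 1,5-hydrogen shifts to the most substituted isomer) gives the silyl dienol ether F2. A Lewis-acid-catalysed Mukaiyama–Michael addition to 42 (Me3SiNTf2, 10 mol%, CH2Cl2, −78 °C; mild acidic work-up) returns to the route at 44.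

Step 19. The hydrazone dianion may fragment slowly, s-BuLi may open the side-chain oxirane during the warm-up, or the hindered alkenyllithium may form the boronate complex sluggishly. The fallback replaces the Shapiro elimination by halogen–lithium exchange. It sets out from 31: condensation with hydrazine (N2H4·H2O, Et3N, EtOH) gives the hydrazone F3, and iodination (I2, tetramethylguanidine, THF; Barton vinyl iodide synthesis) gives the alkenyl iodide F4. Iodine–lithium exchange (t-BuLi, THF, −78 °C, no warming) delivers the alkenyllithium and returns to the route at 33, which continues with 28 to 36.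

Further compounds

F1 | step 26 | C3 α-bromo ketone of 44 | CC(C)(C)[Si](C)(C)O[C@@H]2C[C@@H](C)[C@@]3(C[C@H]5C(=O)O[C@H]6C[C@@](C)(O[Si](CC)(CC)CC)C([C@H](C)CCCO[Si](c7ccccc7)(c7ccccc7)C(C)(C)C)=C[C@H]65)C(=O)C(Br)C(C)=C3C[C@H]2C(=C)CO[Si](C)(C)C(C)(C)C
F2 | step 25 | trimethylsilyl dienol ether of 21 (C2(OSiMe3)=C1, C4=C5) | CC(C)(C)[Si](C)(C)O[C@@H]1C[C@@H](C)C2=C(O[Si](C)(C)C)CC(C)=C2C[C@H]1C(=C)CO[Si](C)(C)C(C)(C)C
F3 | step 19 | hydrazone of 31 | CC(C)(C)[Si](C)(C)O[C@@H]1C[C@@](C)(O)C(=NN)C[C@H]1C2(C)CO2
F4 | step 19 | C5' alkenyl iodide (C5'=C6') | CC(C)(C)[Si](C)(C)O[C@@H]1C[C@@](C)(O)C(I)=C[C@H]1C2(C)CO2
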